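(Its constants were chosen freely, and the outcome is calculated.)

A neighbour of this flask, with 1.20 equiv of second substrate instead of 2.00 equiv, is the test waiting at the end; you start with the flask as charged.

starting material 0.80 M; partner 1.05 equiv; second substrate 2.00 equiv; third substrate 0.500 equiv; protic impurity 0.240 M; time 25 min

- how much of the starting material has reacted by 25 min
- how much target there is at 25 min, in percent of the starting material charged

    starting material + partner → target (k1 = 0.81 M⁻¹ s⁻¹)
    second substrate + partner → second product (k2 = 0.11 M⁻¹ s⁻¹)
    third substrate + partner → third product (k3 = 1.7 M⁻¹ s⁻¹)
    partner + protic impurity → quenched reagent (k4 = 0.014 M⁻¹ s⁻¹)

Climb the ladder of the partner's half-lives, each step taken alone at the charged concentrations, fastest first. The third substrate gives 1.02 s, the starting material 1.07 s, the second substrate 3.94 s and the protic impurity 3.4 min, while you are asked at 25 min. The substrates work on a scale of seconds and well ahead of the impurity, so you reckon a split, not a clock.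

The zero of the scale is equal constants for the substrates, with the impurity set aside: the partner then spreads by charge and each substrate loses 30.0 %. Real constants differ, but every substrate meets the same partner, so each keeps the fraction exp(−kD), where k is its constant and D, the dose, is the time integral of the partner concentration. Half of the starting material goes at a dose of 0.856 M·s. Adding what the other two substrates take at that dose gives 1.06 equiv, the price of half: the equivalents of partner the substrates together consume while half of the starting material reacts. The impurity takes 0.00359 equiv at that dose, so the flask falls short by 0.0165 equiv. The starting material's share of the last partner is 50.4 %, so I expect 49.2 %. Nothing in the scheme consumes the target, so its yield equals the conversion.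

The forecast gave 49 % (46 % to 52 %) for both, holding that “the outcome is set by how the 0.84 M of partner is split among the competing substrates, not by time”. The simulation gives 49.2 % and 49.2 %. The substrate steps ran while the partner lasted, with half of the turnover of starting material to target done by 0.599 s and the partner, the limiting reagent, at 0 % by 2.50 min. From then to 250 min the flask held 50.8 % of its starting material. In the neighbour with 1.20 equiv, the price falls to 0.991 equiv, leaving a surplus of 0.0553 equiv, of which the starting material takes 56.0 %, which points to 53.1 %; that neighbour flask reached 53.1 %.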